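**Plan**
- Retrosynthesis: the ferulate ester C–O bond is cut first (rebuilt on the 3-OH from Meldrum's acid and vanillin), the side-chain methyl ketone is traced back to a terminal alkene (Wacker oxidation), and the piperidine ring is then cut at N1–C2 and C3–C4; the C6–chain bond is cut last.
- Enabling feature: in the piperidine ring, N1–C2(CH3)–C3(O) is a masked α-oxygenated acetone (C2 = carbonyl carbon, C3 = its enolisable α-carbon), while N1 and C4 are linked through C6–C5 as in a β-amino aldehyde. One Friedländer-type cyclocondensation of a β-amino acetal with methoxyacetone can therefore close the ring.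
- Forward order: the C12 chain is joined to C6 by Grignard addition to a sulfinimine, the ring is closed in one operation as a 2,3-dihydropyridine (C2 and C3 left sp2), the ring is reduced, and the ester is assembled last.
- Stereochemistry: C6 comes from (R)-tert-butanesulfinamide; C2 is set by axial hydride addition to the cyclic imine (2,6-cis); C3 is set by LiBH(s-Bu)3 reduction of the N-Boc 3-ketone anti to the 2-methyl and 6-alkyl groups (all-cis).

Key step: step 5

Assumption: atom numbers in the text follow the piperidine ring of the target (N1, C2 methyl-bearing, C3 oxygen-bearing, C6 chain-bearing), and the target is isolated as the free base.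

Step 1
Reactants: 1 3,3-diethoxypropan-1-ol
Product: 2 3,3-diethoxypropanal
Conditions: (COCl)2, DMSO, CH2Cl2, −78 °C; Et3N, −78 → 0 °C; used crude
Reagents that add atoms: none
Why: Swern oxidation stops at the aldehyde, and its anhydrous, finally basic medium should leave the diethyl acetal untouched.

Step 2
Reactants: 2 3,3-diethoxypropanal; 3 (R)-2-methylpropane-2-sulfinamide
Product: 4 (R,E)-N-(3,3-diethoxypropylidene)-2-methylpropane-2-sulfinamide
Conditions: CuSO4 (anhydrous), CH2Cl2, rt
Reagents that add atoms: none
Why: CuSO4-mediated condensation of a sulfinamide with an aldehyde should give the E-sulfinimine under conditions too mild to ionise the acetal.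

Step 3
Reactants: 4 (R,E)-N-(3,3-diethoxypropylidene)-2-methylpropane-2-sulfinamide; 5 12-bromododec-1-ene
Product: 7 (R)-N-[(3S)-1,1-diethoxypentadec-14-en-3-yl]-2-methylpropane-2-sulfinamide, via Grignard reagent 6 (not isolated)
Conditions: 5, Mg, I2 (cat.), Et2O, reflux; then 4, CH2Cl2, −48 °C → rt; aq. NH4Cl
Reagents that add atoms: none
Why: Grignard addition to a tert-butanesulfinyl aldimine in a non-coordinating solvent runs through a six-membered chair transition state with Mg bound to the sulfinyl oxygen, so the (R)-auxiliary should direct the alkyl group to the Si face of C=N and set C6 as S.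

Step 4
Reactants: 7 (R)-N-[(3S)-1,1-diethoxypentadec-14-en-3-yl]-2-methylpropane-2-sulfinamide
Product: 8 (3S)-1,1-diethoxypentadec-14-en-3-amine
Conditions: HCl (4 M in dioxane), EtOH, 0 °C; then aq. NaOH
Reagents that add atoms: none
Why: acid alcoholysis cleaves the N–S bond of the sulfinamide, and ethanol as solvent makes any acetal exchange degenerate, so the free β-amino acetal should be obtained with C6 untouched.

Step 5
Reactants: 8 (3S)-1,1-diethoxypentadec-14-en-3-amine; 9 1-methoxypropan-2-one
Product: 12 (2S)-2-(dodec-11-en-1-yl)-5-methoxy-6-methyl-2,3-dihydropyridine, via ketimine 10 (not isolated), via 4-ethoxytetrahydropyridine 11 (not isolated)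
Conditions: 9 (1.5 equiv), 4 Å molecular sieves, CH2Cl2, rt; then CF3CO2H (2.5 equiv), 0.05 M, argon, 0 → 40 °C; cold aq. NaOH; used crude
Reagents that add atoms: none
Why: Proposed new method: amine 8 and methoxyacetone first give ketimine 10 (N1–C2 bond); CF3CO2H then ionises the diethyl acetal to an oxocarbenium ion at C4 while the iminium equilibrates with its enamine, whose oxygen-bearing carbon C3 attacks C4 (C3–C4 bond) to give 11, and a second enamine-driven loss of ethanol delivers the conjugated 1-azadiene 12. The closest known reaction types are the Friedländer quinoline annulation (o-aminoaryl aldehyde plus ketone, the same two bonds) and the acid cyclisation of enamines of aminoacetals in Knorr-type and Pomeranz–Fritsch-type ring syntheses; the new element is the transfer to a saturated β-amino acetal and a non-activated α-alkoxy ketone. The six-membered ring closes in a 6-(enolendo)-exo-trig mode, with the enamine C2=C3 inside and the C4 oxocarbenium outside the forming ring. No stereocentre is created: C2 and C3 are deliberately left sp2 for later control from C6, and C6 is neither enolisable nor ionisable under these conditions. The step needs regioselectivity for C3 over the C2-methyl group, expected because acid-mediated enamine formation of unsymmetrical methyl ketones engages the more substituted, here oxygen-stabilised, α-carbon as in acid-catalysed Friedländer annulations; it also needs ring closure to win over oligomerisation, which the acetal secures by keeping C4 silent until nitrogen is tied up as the ketimine, helped by dilution, and air is excluded so that 12 should not aromatise.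

Step 6
Reactants: 12 (2S)-2-(dodec-11-en-1-yl)-5-methoxy-6-methyl-2,3-dihydropyridine
Product: 14 tert-butyl (2S,6R)-2-(dodec-11-en-1-yl)-5-methoxy-6-methyl-3,6-dihydro-2H-pyridine-1-carboxylate, via tetrahydropyridine 13 (not isolated)
Conditions: NaBH4, MeOH, −40 → 0 °C; then Boc2O, Et3N, 40 °C
Reagents that add atoms: di-tert-butyl dicarbonate, CC(C)(C)OC(=O)OC(=O)OC(C)(C)C
Why: 1,2-reduction of the conjugated cyclic imine should deliver hydride axially to C2 of the half-chair that keeps the C6 chain pseudo-equatorial, giving the 2,6-cis amine 13, which is converted in the same flask into its carbamate because the free enol-ether amine is sensitive (imine reduction, then N-acylation).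

Step 7
Reactants: 14 tert-butyl (2S,6R)-2-(dodec-11-en-1-yl)-5-methoxy-6-methyl-3,6-dihydro-2H-pyridine-1-carboxylate
Product: 15 tert-butyl (2R,6S)-6-(dodec-11-en-1-yl)-2-methyl-3-oxopiperidine-1-carboxylate
Conditions: HCl (1 M aq., 0.2 equiv), THF, 0 °C → rt
Reagents that add atoms: water, O
Why: methyl enol ethers hydrolyse under dilute acid far faster than a Boc group is cleaved or C2 is epimerised, so the masked 3-ketone should be released cleanly (enol ether hydrolysis).

Step 8
Reactants: 15 tert-butyl (2R,6S)-6-(dodec-11-en-1-yl)-2-methyl-3-oxopiperidine-1-carboxylate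
Product: 16 tert-butyl (2R,3R,6S)-6-(dodec-11-en-1-yl)-3-hydroxy-2-methylpiperidine-1-carboxylate
Conditions: LiBH(s-Bu)3 (L-Selectride), THF, −78 °C; aq. NH4Cl at −78 °C
Reagents that add atoms: none
Why: in the N-Boc ketone, A(1,3) strain places the 2-methyl and 6-alkyl groups axial on one face, so the bulky hydride should attack C3 from the opposite face and give the all-cis alcohol (substrate-controlled ketone reduction); the cold quench avoids attack of the alkoxide on the carbamate.

Step 9
Reactants: 16 tert-butyl (2R,3R,6S)-6-(dodec-11-en-1-yl)-3-hydroxy-2-methylpiperidine-1-carboxylate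
Product: 17 tert-butyl (2R,3R,6S)-3-hydroxy-2-methyl-6-(11-oxododecyl)piperidine-1-carboxylate
Conditions: PdCl2 (10 mol %), CuCl (20 mol %), O2 (1 atm), DMF/H2O 7:1, rt
Reagents that add atoms: water, O (the carbonyl oxygen; O2 is the terminal oxidant)
Why: Wacker–Tsuji oxidation converts a terminal alkene into the methyl ketone with Markovnikov selectivity and should tolerate the carbamate and the secondary alcohol.

Step 10
Reactants: 17 tert-butyl (2R,3R,6S)-3-hydroxy-2-methyl-6-(11-oxododecyl)piperidine-1-carboxylate; 18 2,2-dimethyl-1,3-dioxane-4,6-dione (Meldrum's acid)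
Product: 19 3-{[(2R,3R,6S)-1-(tert-butoxycarbonyl)-2-methyl-6-(11-oxododecyl)piperidin-3-yl]oxy}-3-oxopropanoic acid
Conditions: 18 (1.2 equiv), toluene, 90 °C; used crude
Reagents that add atoms: none
Why: thermal ring-opening of Meldrum's acid by an alcohol gives the malonic half ester with loss of acetone and works even for hindered alcohols, with retention at C3 because only the O–H bond reacts.

Step 11
Reactants: 19 3-{[(2R,3R,6S)-1-(tert-butoxycarbonyl)-2-methyl-6-(11-oxododecyl)piperidin-3-yl]oxy}-3-oxopropanoic acid; 20 4-hydroxy-3-methoxybenzaldehyde (vanillin)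
Product: 21 tert-butyl (2R,3R,6S)-3-{[(E)-3-(4-hydroxy-3-methoxyphenyl)prop-2-enoyl]oxy}-2-methyl-6-(11-oxododecyl)piperidine-1-carboxylate
Conditions: 20 (1.1 equiv), pyridine, piperidine (0.2 equiv), 50 °C
Reagents that add atoms: none
Why: the Knoevenagel–Doebner condensation of a malonic half ester with an aryl aldehyde gives the E-cinnamate by decarboxylative elimination and tolerates the free phenol, and the far more acidic malonate should react well before the side-chain methyl ketone.

Step 12
Reactants: 21 tert-butyl (2R,3R,6S)-3-{[(E)-3-(4-hydroxy-3-methoxyphenyl)prop-2-enoyl]oxy}-2-methyl-6-(11-oxododecyl)piperidine-1-carboxylate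
Product: 22 (+)-3-O-feruloylcassine, (2R,3R,6S)-2-methyl-6-(11-oxododecyl)piperidin-3-yl (E)-3-(4-hydroxy-3-methoxyphenyl)prop-2-enoate
Conditions: HCl (4 M in dioxane), CH2Cl2, 0 °C → rt; then aq. NaHCO3
Reagents that add atoms: none
Why: anhydrous HCl removes the Boc group as isobutene and CO2 without touching the cinnamate ester, ketone or phenol, and mild basification should release the free amine (carbamate acidolysis).

**Compound list**
1 | 3,3-diethoxypropan-1-ol | OCCC(OCC)OCC | starting material
2 | 3,3-diethoxypropanal | O=CCC(OCC)OCC | intermediate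
3 | (R)-2-methylpropane-2-sulfinamide | CC(C)(C)[S@@](=O)N | starting material
4 | (R,E)-N-(3,3-diethoxypropylidene)-2-methylpropane-2-sulfinamide | CCOC(OCC)C/C=N/[S@](=O)C(C)(C)C | intermediate
5 | 12-bromododec-1-ene | C=CCCCCCCCCCCBr | starting material
6 | dodec-11-en-1-ylmagnesium bromide | C=CCCCCCCCCCC[Mg]Br | intermediate
7 | (R)-N-[(3S)-1,1-diethoxypentadec-14-en-3-yl]-2-methylpropane-2-sulfinamide | C=CCCCCCCCCCC[C@@H](CC(OCC)OCC)N[S@](=O)C(C)(C)C | intermediate
8 | (3S)-1,1-diethoxypentadec-14-en-3-amine | C=CCCCCCCCCCC[C@@H](CC(OCC)OCC)N | intermediate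
9 | 1-methoxypropan-2-one (methoxyacetone) | COCC(C)=O | starting material
10 | (3S)-1,1-diethoxy-N-(1-methoxypropan-2-ylidene)pentadec-14-en-3-amine | C=CCCCCCCCCCC[C@@H](CC(OCC)OCC)N=C(C)COC | intermediate
11 | (2S)-2-(dodec-11-en-1-yl)-4-ethoxy-5-methoxy-6-methyl-2,3,4,5-tetrahydropyridine (mixture at C4 and C5 of this ring) | C=CCCCCCCCCCC[C@H]1CC(OCC)C(OC)C(C)=N1 | intermediate
12 | (2S)-2-(dodec-11-en-1-yl)-5-methoxy-6-methyl-2,3-dihydropyridine | C=CCCCCCCCCCC[C@H]1CC=C(OC)C(C)=N1 | intermediate
13 | (2S,6R)-2-(dodec-11-en-1-yl)-5-methoxy-6-methyl-1,2,3,6-tetrahydropyridine | C=CCCCCCCCCCC[C@H]1CC=C(OC)[C@@H](C)N1 | intermediate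
14 | tert-butyl (2S,6R)-2-(dodec-11-en-1-yl)-5-methoxy-6-methyl-3,6-dihydro-2H-pyridine-1-carboxylate | C=CCCCCCCCCCC[C@H]1CC=C(OC)[C@@H](C)N1C(=O)OC(C)(C)C | intermediate
15 | tert-butyl (2R,6S)-6-(dodec-11-en-1-yl)-2-methyl-3-oxopiperidine-1-carboxylate | C=CCCCCCCCCCC[C@H]1CCC(=O)[C@@H](C)N1C(=O)OC(C)(C)C | intermediate
16 | tert-butyl (2R,3R,6S)-6-(dodec-11-en-1-yl)-3-hydroxy-2-methylpiperidine-1-carboxylate | C=CCCCCCCCCCC[C@H]1CC[C@@H](O)[C@@H](C)N1C(=O)OC(C)(C)C | intermediate
17 | tert-butyl (2R,3R,6S)-3-hydroxy-2-methyl-6-(11-oxododecyl)piperidine-1-carboxylate | CC(=O)CCCCCCCCCC[C@H]1CC[C@@H](O)[C@@H](C)N1C(=O)OC(C)(C)C | intermediate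
18 | 2,2-dimethyl-1,3-dioxane-4,6-dione (Meldrum's acid) | CC1(C)OC(=O)CC(=O)O1 | starting material
19 | 3-{[(2R,3R,6S)-1-(tert-butoxycarbonyl)-2-methyl-6-(11-oxododecyl)piperidin-3-yl]oxy}-3-oxopropanoic acid | CC(=O)CCCCCCCCCC[C@H]1CC[C@@H](OC(=O)CC(=O)O)[C@@H](C)N1C(=O)OC(C)(C)C | intermediate
20 | 4-hydroxy-3-methoxybenzaldehyde (vanillin) | COc1cc(C=O)ccc1O | starting material
21 | tert-butyl (2R,3R,6S)-3-{[(E)-3-(4-hydroxy-3-methoxyphenyl)prop-2-enoyl]oxy}-2-methyl-6-(11-oxododecyl)piperidine-1-carboxylate | COc1cc(/C=C/C(=O)O[C@@H]2CC[C@H](CCCCCCCCCCC(C)=O)N(C(=O)OC(C)(C)C)[C@@H]2C)ccc1O | intermediate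
22 | (+)-3-O-feruloylcassine, (2R,3R,6S)-2-methyl-6-(11-oxododecyl)piperidin-3-yl (E)-3-(4-hydroxy-3-methoxyphenyl)prop-2-enoate | COc1cc(/C=C/C(=O)O[C@@H]2CC[C@H](CCCCCCCCCCC(C)=O)N[C@@H]2C)ccc1O | target

**Step count and risks**
Total step count: 12. Longest linear sequence: 12 steps (1 to 22); all other components are purchased.

Steps most likely to fail:

1. Step 5 (Proposed new method). The enamine may form toward the C2-methyl group and close the regioisomeric ring, the ketimine may condense intermolecularly, or the dihydropyridine may be oxidised by air to the pyridine with loss of the C6 stereocentre. The fallback makes the two bonds in separate known operations; it sets out from 8 and 9 and returns at 12. Amine 8 is converted with Boc2O into tert-butyl N-[(3S)-1,1-diethoxypentadec-14-en-3-yl]carbamate F1. Methoxyacetone 9 is silylated (Me3SiCl, Et3N, NaI, MeCN) to the (Z)-silyl enol ether F2. Mukaiyama addition of F2 to the acetal of F1 (Me3SiOSO2CF3 cat., CH2Cl2, −78 °C) forms the C3–C4 bond regiospecifically in β-ethoxy ketone F3. CF3CO2H then removes the Boc group, and the freed amine condenses with the ketone (N1–C2) and loses ethanol to give 12.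

2. Step 3. Chelation of Mg by the acetal oxygens may erode facial selectivity, or the basic Grignard reagent may deprotonate the sulfinimine α-carbon and trigger loss of ethoxide. The fallback exchanges the roles of the partners; it sets out from 5 (through Grignard reagent 6) and returns at 8. Reagent 6 is formylated with DMF to tridec-12-enal F4, which is condensed with (S)-2-methylpropane-2-sulfinamide (CuSO4) to sulfinimine F5. Addition of the titanium enolate of ethyl acetate (LiN(i-Pr)2, ClTi(Oi-Pr)3, THF, −78 °C) through a closed transition state should give the (3S)-β-amino ester F6. Reduction with i-Bu2AlH at −78 °C gives aldehyde F7, and HCl/EtOH/HC(OEt)3 forms the acetal and removes the sulfinyl group to return 8 after basification.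

3. Step 6. Hydride may add to both faces of the flattened conjugated imine (2,6-trans isomer), and acylation of the hindered nitrogen may be slow. The fallback replaces kinetic by thermodynamic control; it sets out from 12 (through 13) and returns at 15. Crude amine 13 is hydrolysed with aqueous HCl to (2R,6S)-6-(dodec-11-en-1-yl)-2-methylpiperidin-3-one F8. C2, now α to the ketone, is equilibrated as the free base (NaHCO3, MeOH) toward the 2,6-diequatorial cis isomer, and Boc2O then gives 15.

**Further compounds**
F1 | step 5 | tert-butyl N-[(3S)-1,1-diethoxypentadec-14-en-3-yl]carbamate | C=CCCCCCCCCCC[C@@H](CC(OCC)OCC)NC(=O)OC(C)(C)C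
F2 | step 5 | (Z)-[(1-methoxyprop-1-en-2-yl)oxy]trimethylsilane | CO/C=C(/C)O[Si](C)(C)C
F3 | step 5 | tert-butyl N-[(6S)-4-ethoxy-3-methoxy-2-oxooctadec-17-en-6-yl]carbamate | C=CCCCCCCCCCC[C@@H](CC(OCC)C(OC)C(C)=O)NC(=O)OC(C)(C)C
F4 | step 3 | tridec-12-enal | C=CCCCCCCCCCCC=O
F5 | step 3 | (S,E)-2-methyl-N-(tridec-12-en-1-ylidene)propane-2-sulfinamide | C=CCCCCCCCCCC/C=N/[S@@](=O)C(C)(C)C
F6 | step 3 | ethyl (3S)-3-{[(S)-tert-butylsulfinyl]amino}pentadec-14-enoate | C=CCCCCCCCCCC[C@@H](CC(=O)OCC)N[S@@](=O)C(C)(C)C
F7 | step 3 | (S)-2-methyl-N-[(3S)-1-oxopentadec-14-en-3-yl]propane-2-sulfinamide | C=CCCCCCCCCCC[C@@H](CC=O)N[S@@](=O)C(C)(C)C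
F8 | step 6 | (2R,6S)-6-(dodec-11-en-1-yl)-2-methylpiperidin-3-one | C=CCCCCCCCCCC[C@H]1CCC(=O)[C@@H](C)N1
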